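## The problem

1. Target 23 is a C25 hydrogen sulfate. A Δ1(10)-octalin is tied through the quaternary carbon C9 to the chain C11–C16, which branches at C13 (CH2OSO3H) and ends in a β-substituted butenolide. Halimane numbering is used: ring A = C1–C2–C3–C4–C5–C10, ring B = C5–C6–C7–C8–C9–C10, C17 on C8, C18/C19 on C4, C20 on C9.
2. The rings share one sp3 carbon (C5–H) and one sp2 carbon (C10). The trisubstituted C1=C10 bond has the tetrasubstituted C5=C10 isomer as its acid-accessible sink, so the alkene must be placed by mechanism and never pass through a C10 cation.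
3. C8 (tertiary) and C9 (quaternary) are vicinal with C17 and C20 trans (C17 cis to the chain), the opposite of what biogenetic 1,2-shifts give. C5 is 1,3 to C9 across the flat C10.
4. C8 can control C9 directly on a ring enolate, and the C8/C9 pair can control C5 through the half-chair of ring B. One catalytic event at C8 can therefore be relayed to the whole bicycle.
5. C13 lies three bonds from C9 on a flexible chain, cannot feel the ring, and needs reagent control.
6. The butenolide is sensitive to base, hydride and organocopper reagents, and the sulfate brings polarity and acidity. Both must come last, and the late steps must be neutral or basic for the sake of the alkene.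
7. The enabling feature is ring A itself. It is a cyclohexene whose only double bond C1=C10 lies opposite the C3–C4 bond, a complete Diels–Alder retron (C2–C1=C10–C5 from a diene, C3–C4 from a dienophile). The quaternary C4 sits "ortho" to C5 and bears two identical methyl groups, so a stereocentre made there by an α-methylacrolein vanishes when CHO becomes CH3.

## Retrosynthesis

**O–S bond: 23 ⇒ 21 (via salt 22).** The sulfate is cut first because it tolerates no chromatography-heavy or acidic chemistry. The forward step asks only for O-sulfation of a primary alcohol in a basic medium that spares lactone and alkene.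

**C16–C(β-butenolide) bond: 21 ⇒ 18 + 19 (via borane 20).** Cutting the sp3–sp2 bond brings the intact lactone in as bromobutenolide 19. Building the ring from a ketol or a furan would cost two to four steps on the full molecule. Precursor 18 carries only an allyl group. The hydroboration must pick the monosubstituted alkene over C1=C10, and the coupling must spare the lactone.

**C13–C14 bond: 18 ⇒ 15 + 16 (via aldehyde 17).** C13 is α to the carbon that becomes CH2O, so at the aldehyde level it is the natural nucleophilic site. Cutting C12–C13 instead would need a chiral five-carbon fragment, a C12 electrophile and protecting groups. Precursor 15 is unbranched. The forward step is a catalyst-controlled α-allylation with allylsilane 16.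

**C13–CHO bond: 15 ⇒ 14.** The four-carbon aldehyde chain equals an allyl group plus one carbon, which is a hydroformylation. C9 therefore only has to carry an inert allyl group through the ring construction, and no protecting group is needed. The forward reaction must be linear-selective and ignore C1=C10.

**C4–C5 and C2–C3 bonds (key): 14 ⇒ 12 ⇒ 10 + 11.** Re-oxidising one C4 methyl to CHO (12) exposes the Diels–Alder retron. Ring A falls apart into the monocyclic vinylcyclohexene 10 and methacrolein 11.
- This one cut removes a ring, a quaternary carbon, the C5 stereocentre and the alkene-position problem.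
- Cuts through C10 cations or C1 ketones leave the alkene position open.
- The forward step needs "ortho" regiochemistry and attack on the face of 10 anti to the C9 allyl group. The endo/exo ratio is irrelevant.

**C10–C1 bond: 10 ⇒ 8 + 9; 8 ⇒ 6 (via enolate 7).** The diene is a vinylated enol triflate. Ketone 6 can enolise only towards C5, so triflate 8 forms as one regioisomer.

**C8–C17, C9–C20 and C9–C11 bonds: 6 ⇒ 4 (via enolate 5) ⇒ 2 + 3 ⇒ 1.** Both methyl groups are added to enone 4 in one flask, one as nucleophile and one as electrophile. The order of substituents matters. The electrophile enters anti to C17, so the trans C17/C20 pattern requires the chain to be on the enone already and methyl to be the electrophile. Enone 4 comes from iodoenone 2 and allylstannane 3, and 2 comes from cyclohexenone 1.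

## Roads not taken

**Alternative 1:** This is the most obvious cut. The chain is severed near C11/C12 and the bicycle is taken from the terpene pool, starting from (+)-sclareolide A1. The forward key step is an acid-triggered friedo rearrangement: C8 cation, 9→8 hydride shift, 10→9 methyl shift, then loss of H-1 to give acid A2.
- The shifts are anti and suprafacial, so C17 and C20 always end up cis.
- A2 is (5S,8S,9R) whereas 23 is (5R,8S,9S). The enantiomeric pool would correct C5 and C9 but invert C8, so neither antipode can give the relative configuration.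
- The terminating proton loss is not controlled and drifts to the 5(10)-ene.
- The chosen plan sets the trans pattern by the order of two bond formations and fixes the alkene pericyclically.

**Alternative 2:** Ring B triflate 8 is kept, and ring A is closed by cation–olefin cyclisation. Coupling 8 with a homoprenyl metal gives A3. Protonation gives the C4 cation, C5 attacks, and the C10 cation loses a proton. This saves the CHO→CH3 correction. However, the C10 cation chooses among H-1, H-5 and a Wagner–Meerwein shift from the adjacent quaternary C9, and under acid the tetrasubstituted olefin A4 is the sink. The allyl handle is exposed to the same acid. The cycloaddition gives up one redox step to gain certainty about the alkene.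

**Alternative 3:** Ring A is made first, and C9–C11 is formed by a [3,3] shift. Allylic alcohol A5 (C1–OH, C9=C10) would undergo an Eschenmoser–Claisen rearrangement to amide A6, which transfers chirality from C1 to C9 and also places C1=C10 correctly.
- It needs three separate stereocontrol events before the key step: C5, C1 and C8.
- C8 sits at an epimerisable vinylogous position in the enone precursor.
- The new bond must form syn to the C8 methyl group, which is pseudoaxial because of A1,2 strain.
- The run-up is longer than the whole bicycle synthesis proposed here, and A6 still lacks the chain.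

Key step: step 6

Assumptions:
- The target is taken as the free hydrogen sulfate drawn in the SMILES. It is liberated cold from its pyridinium salt and would be stored as a salt.
- C4 in 12 and 13 is written without a descriptor on purpose, because both epimers are carried on and converge in 14.

## Steps

Step 1
Reactants: 1 cyclohex-2-en-1-one
Product: 2 2-iodocyclohex-2-en-1-one
Conditions: I2 (1.5 equiv), pyridine–CH2Cl2 (1:1), 0 °C → rt
Reagents that add atoms: iodine, II
Why: α-Iodination of an enone by a Baylis–Hillman-type sequence: conjugate addition of pyridine, iodination of the enolate, then elimination. This is a standard entry to α-coupling partners.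

Step 2
Reactants: 2 2-iodocyclohex-2-en-1-one; 3 allyltributylstannane
Product: 4 2-(prop-2-en-1-yl)cyclohex-2-en-1-one
Conditions: PdCl2(PhCN)2 (5 mol %), AsPh3 (10 mol %), CuI (10 mol %), NMP, rt
Reagents that add atoms: none
Why: Stille coupling of an α-iodoenone. The soft AsPh3/CuI system works at room temperature, which should keep the allyl double bond out of conjugation.

Step 3
Reactants: 4 2-(prop-2-en-1-yl)cyclohex-2-en-1-one
Product: 6 (2S,3S)-2,3-dimethyl-2-(prop-2-en-1-yl)cyclohexan-1-one, via bromomagnesium (3S)-enolate 5 (not isolated)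
Conditions: MeMgBr (1.3 equiv), Cu(OTf)2 (3 mol %), chiral hydroxyalkyl-imidazolinium salt (NHC precursor, 4 mol %, the enantiomer that sends Me to the Si face of C-3), Et2O, −30 °C; then MeI (5 equiv), HMPA, −30 °C → rt
Reagents that add atoms: methylmagnesium bromide, C[Mg]Br; iodomethane, CI
Why: Cu-catalysed asymmetric conjugate addition of a Grignard reagent to an α-substituted cyclic enone with enolate trapping, where C8 is set by the ligand. In enolate 5 the C8 methyl is pseudoaxial (A1,2 strain with the allyl group), so MeI enters anti to it and sets C9 with C17/C20 trans.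

Step 4
Reactants: 6 (2S,3S)-2,3-dimethyl-2-(prop-2-en-1-yl)cyclohexan-1-one
Product: 8 (5S,6S)-5,6-dimethyl-6-(prop-2-en-1-yl)cyclohex-1-en-1-yl trifluoromethanesulfonate, via potassium enolate 7 (not isolated)
Conditions: KHMDS, THF, −78 °C; PhNTf2, −78 → 0 °C
Reagents that add atoms: potassium hexamethyldisilazide, C[Si](C)(C)[N-][Si](C)(C)C.[K+] (potassium stays only in 7); N-phenylbis(trifluoromethanesulfonimide), O=S(=O)(N(c1ccccc1)S(=O)(=O)C(F)(F)F)C(F)(F)F
Why: Enol triflate formation. C9 is quaternary, so only the C5 side can be deprotonated and a single regioisomer should form, with no stereocentre touched.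

Step 5
Reactants: 8 (5S,6S)-5,6-dimethyl-6-(prop-2-en-1-yl)cyclohex-1-en-1-yl trifluoromethanesulfonate; 9 tributyl(vinyl)stannane
Product: 10 (5S,6S)-1-ethenyl-5,6-dimethyl-6-(prop-2-en-1-yl)cyclohex-1-ene
Conditions: Pd(PPh3)4 (5 mol %), LiCl (3 equiv), THF, reflux
Reagents that add atoms: none
Why: Stille vinylation of an enol triflate, well known for triflates flanked by a quaternary carbon. A Heck closure onto the allyl group would be 4-exo or 5-endo and should not compete.

Step 6
Reactants: 10 (5S,6S)-1-ethenyl-5,6-dimethyl-6-(prop-2-en-1-yl)cyclohex-1-ene; 11 methacrolein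
Product: 12 (5S,6S,8aS)-1,5,6-trimethyl-5-(prop-2-en-1-yl)-1,2,3,5,6,7,8,8a-octahydronaphthalene-1-carbaldehyde (both C1 epimers; C1 = halimane C4)
Conditions: 11 (5 equiv), Me2AlCl (0.3 equiv), 2,6-di-tert-butylpyridine (0.1 equiv), CH2Cl2, −78 → −30 °C
Reagents that add atoms: none
Why: This is a Lewis-acid-catalysed, concerted but asynchronous [4π+2π] Diels–Alder reaction of an outer-ring 1-vinylcyclohexene with an α-substituted acrolein, a type with close precedent also for dienes that carry a quaternary carbon next to the inner diene carbon. Ring A is closed by intermolecular annulation in which the C2–C3 bond (CH2 to CH2) leads and the C4–C5 bond follows, and the new π bond can only appear between C1 and C10, so the alkene position is fixed by the mechanism and not by a proton loss. The "ortho" regiochemistry (C4 to C5) rests on the larger HOMO coefficient at the unsubstituted terminus C2 induced by the ring residue on C5 and on the lower steric cost of starting bond formation there; the alkyl branch on C10 opposes it only weakly and aldehyde coordination sharpens the preference. C5 is controlled by ring B: with the C8 methyl equatorial, its cis neighbour, the C9 allyl group, is pseudoaxial and covers the β face of the diene, while the α face shows only H-6ax, H-8ax and the pseudoequatorial C20, and the flipped half-chair has an axial methyl on each face and should be less reactive. Attack from the α face puts C4 cis to C20 and H-5 cis to C11 and C17, as in 23. The quaternary C4 forms as an endo/exo mixture without control, which does not matter because step 7 erases that centre. The quaternary C9 also favours the reactive s-cis rotamer, since in the s-trans form C2 would clash with the C9 substituents. The isolated allyl group is neither a diene nor a competent ene partner at this temperature, and the aluminium reagent with the hindered base removes protons that could isomerise 10.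

Step 7
Reactants: 12 (5S,6S,8aS)-1,5,6-trimethyl-5-(prop-2-en-1-yl)-1,2,3,5,6,7,8,8a-octahydronaphthalene-1-carbaldehyde
Product: 14 (1S,2S,4aR)-1,2,5,5-tetramethyl-1-(prop-2-en-1-yl)-1,2,3,4,4a,5,6,7-octahydronaphthalene, via hydrazone 13 (not isolated)
Conditions: N2H4·H2O, KOH, diethylene glycol, Ar (degassed), 130 °C, then 200 °C with removal of water
Reagents that add atoms: hydrazine, NN (nitrogen stays only in 13; none in 14)
Why: Wolff–Kishner reduction (Huang-Minlon procedure), the usual way to turn a neopentyl, non-enolisable C4 aldehyde of a terpenoid into the second methyl group. Both C4 epimers converge to the single compound 14, and unactivated alkenes are not moved by KOH in a glycol.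

Step 8
Reactants: 14 (1S,2S,4aR)-1,2,5,5-tetramethyl-1-(prop-2-en-1-yl)-1,2,3,4,4a,5,6,7-octahydronaphthalene
Product: 15 4-[(1S,2S,4aR)-1,2,5,5-tetramethyl-1,2,3,4,4a,5,6,7-octahydronaphthalen-1-yl]butanal
Conditions: CO/H2 (1:1, 10 bar), Rh(acac)(CO)2 (1 mol %), Xantphos (4 mol %), toluene, 70 °C
Reagents that add atoms: carbon monoxide, [C-]#[O+]
Why: Linear-selective Rh hydroformylation with a wide-bite-angle diphosphine. Only the monosubstituted alkene should react, since the hindered trisubstituted C1=C10 is inert. The allyl handle becomes C11–C13 plus the future CH2O carbon, already at the oxidation level needed for step 9.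

Step 9
Reactants: 15 4-[(1S,2S,4aR)-1,2,5,5-tetramethyl-1,2,3,4,4a,5,6,7-octahydronaphthalen-1-yl]butanal; 16 allyltrimethylsilane
Product: 18 (2R)-2-{2-[(1S,2S,4aR)-1,2,5,5-tetramethyl-1,2,3,4,4a,5,6,7-octahydronaphthalen-1-yl]ethyl}pent-4-en-1-ol, via (2R)-α-allyl aldehyde 17 (not isolated)
Conditions: 16 (2.5 equiv), (2S,5S)-5-benzyl-2-tert-butyl-3-methylimidazolidin-4-one·TFA (20 mol %), (NH4)2Ce(NO3)6 (2.5 equiv), NaHCO3, DME, −20 °C; crude 17: NaBH4, MeOH, 0 °C
Reagents that add atoms: none
Why: Organo-SOMO α-allylation of a linear aldehyde. The E-enamine is oxidised to a 3π radical cation whose Re face is shielded by the benzyl arm, so the allylsilane adds to the Si face and sets C13 under pure catalyst control (the antipodal catalyst is equally available should the sense be opposite). Immediate reduction prevents epimerisation, and the (R) label becomes (S) in 21 only through a change of CIP priorities.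

Step 10
Reactants: 18 (2R)-2-{2-[(1S,2S,4aR)-1,2,5,5-tetramethyl-1,2,3,4,4a,5,6,7-octahydronaphthalen-1-yl]ethyl}pent-4-en-1-ol; 19 4-bromofuran-2(5H)-one
Product: 21 4-{(4S)-4-(hydroxymethyl)-6-[(1S,2S,4aR)-1,2,5,5-tetramethyl-1,2,3,4,4a,5,6,7-octahydronaphthalen-1-yl]hexyl}furan-2(5H)-one, via C,O-bis(9-BBN) derivative 20 (not isolated)
Conditions: 9-BBN-H (2.3 equiv), THF, 0 °C → rt; then 19, PdCl2(dppf) (5 mol %), AsPh3, K3PO4 (aq), DMF, rt
Reagents that add atoms: 9-borabicyclo[3.3.1]nonane, B1C2CCCC1CCC2 (boron stays only in 20; none in 21)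
Why: 9-BBN discriminates strongly between a monosubstituted and a hindered trisubstituted alkene and masks the OH in situ as a borinate. The B-alkyl Suzuki–Miyaura coupling with a β-bromo-α,β-unsaturated lactone has fast oxidative addition and runs at room temperature with a mild base.

Step 11
Reactants: 21 4-{(4S)-4-(hydroxymethyl)-6-[(1S,2S,4aR)-1,2,5,5-tetramethyl-1,2,3,4,4a,5,6,7-octahydronaphthalen-1-yl]hexyl}furan-2(5H)-one
Product: 23 (2S)-5-(5-oxo-2,5-dihydrofuran-3-yl)-2-{2-[(1S,2S,4aR)-1,2,5,5-tetramethyl-1,2,3,4,4a,5,6,7-octahydronaphthalen-1-yl]ethyl}pentyl hydrogen sulfate, via pyridinium sulfate 22 (not isolated)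
Conditions: SO3·pyridine (3 equiv), pyridine, 0 °C → rt; then Dowex 50W-X8 (H+), MeOH–H2O, 0 °C
Reagents that add atoms: sulfur trioxide–pyridine complex, O=S(=O)([O-])[n+]1ccccc1
Why: O-Sulfation of a primary alcohol with an amine–SO3 complex, in a weakly basic medium that leaves butenolide, alkene and all stereocentres untouched. A short, cold cation exchange releases the free acid.

## Compound list

1 | cyclohex-2-en-1-one | O=C1C=CCCC1 | starting material
2 | 2-iodocyclohex-2-en-1-one | O=C1C(I)=CCCC1 | intermediate
3 | allyltributylstannane | C=CC[Sn](CCCC)(CCCC)CCCC | starting material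
4 | 2-(prop-2-en-1-yl)cyclohex-2-en-1-one | O=C1C(CC=C)=CCCC1 | intermediate
5 | bromomagnesium (3S)-3-methyl-2-(prop-2-en-1-yl)cyclohex-1-en-1-olate | C[C@H]1CCCC(O[Mg]Br)=C1CC=C | intermediate
6 | (2S,3S)-2,3-dimethyl-2-(prop-2-en-1-yl)cyclohexan-1-one | C[C@H]1CCCC(=O)[C@@]1(C)CC=C | intermediate
7 | potassium (5S,6S)-5,6-dimethyl-6-(prop-2-en-1-yl)cyclohex-1-en-1-olate | C[C@H]1CCC=C([O-])[C@@]1(C)CC=C.[K+] | intermediate
8 | (5S,6S)-5,6-dimethyl-6-(prop-2-en-1-yl)cyclohex-1-en-1-yl trifluoromethanesulfonate | C[C@H]1CCC=C(OS(=O)(=O)C(F)(F)F)[C@@]1(C)CC=C | intermediate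
9 | tributyl(vinyl)stannane | C=C[Sn](CCCC)(CCCC)CCCC | starting material
10 | (5S,6S)-1-ethenyl-5,6-dimethyl-6-(prop-2-en-1-yl)cyclohex-1-ene | C[C@H]1CCC=C(C=C)[C@@]1(C)CC=C | intermediate
11 | methacrolein | CC(=C)C=O | starting material
12 | (5S,6S,8aS)-1,5,6-trimethyl-5-(prop-2-en-1-yl)-1,2,3,5,6,7,8,8a-octahydronaphthalene-1-carbaldehyde (C1 epimers) | C[C@H]1CC[C@H]2C(=CCCC2(C)C=O)[C@@]1(C)CC=C | intermediate
13 | hydrazone of 12 | C[C@H]1CC[C@H]2C(=CCCC2(C)C=NN)[C@@]1(C)CC=C | intermediate
14 | (1S,2S,4aR)-1,2,5,5-tetramethyl-1-(prop-2-en-1-yl)-1,2,3,4,4a,5,6,7-octahydronaphthalene | C[C@H]1CC[C@H]2C(=CCCC2(C)C)[C@@]1(C)CC=C | intermediate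
15 | 4-[(1S,2S,4aR)-1,2,5,5-tetramethyl-1,2,3,4,4a,5,6,7-octahydronaphthalen-1-yl]butanal | C[C@H]1CC[C@H]2C(=CCCC2(C)C)[C@@]1(C)CCCC=O | intermediate
16 | allyltrimethylsilane | C=CC[Si](C)(C)C | starting material
17 | (2R)-2-{2-[(1S,2S,4aR)-1,2,5,5-tetramethyl-1,2,3,4,4a,5,6,7-octahydronaphthalen-1-yl]ethyl}pent-4-enal | C[C@H]1CC[C@H]2C(=CCCC2(C)C)[C@@]1(C)CC[C@H](CC=C)C=O | intermediate
18 | (2R)-2-{2-[(1S,2S,4aR)-1,2,5,5-tetramethyl-1,2,3,4,4a,5,6,7-octahydronaphthalen-1-yl]ethyl}pent-4-en-1-ol | C[C@H]1CC[C@H]2C(=CCCC2(C)C)[C@@]1(C)CC[C@H](CC=C)CO | intermediate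
19 | 4-bromofuran-2(5H)-one | O=C1C=C(Br)CO1 | starting material
20 | C16-(9-BBN) alkylborane, O-(9-BBN) borinate of 18 | C[C@H]1CC[C@H]2C(=CCCC2(C)C)[C@@]1(C)CC[C@H](CCCB1C2CCCC1CCC2)COB1C2CCCC1CCC2 | intermediate
21 | 4-{(4S)-4-(hydroxymethyl)-6-[(1S,2S,4aR)-1,2,5,5-tetramethyl-1,2,3,4,4a,5,6,7-octahydronaphthalen-1-yl]hexyl}furan-2(5H)-one | C[C@H]1CC[C@H]2C(=CCCC2(C)C)[C@@]1(C)CC[C@H](CCCC1=CC(=O)OC1)CO | intermediate
22 | pyridinium salt of 23 | C[C@H]1CC[C@H]2C(=CCCC2(C)C)[C@@]1(C)CC[C@H](CCCC1=CC(=O)OC1)COS(=O)(=O)[O-].c1cc[nH+]cc1 | intermediate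
23 | (2S)-5-(5-oxo-2,5-dihydrofuran-3-yl)-2-{2-[(1S,2S,4aR)-1,2,5,5-tetramethyl-1,2,3,4,4a,5,6,7-octahydronaphthalen-1-yl]ethyl}pentyl hydrogen sulfate | C[C@H]1CC[C@H]2C(=CCCC2(C)C)[C@@]1(C)CC[C@H](CCCC1=CC(=O)OC1)COS(=O)(=O)O | target

## Step count and least certain steps

Total step count: 11. Longest linear sequence: 11 (1 → 23). No protecting groups are used.

**Step 6 (key step).**
- What may go wrong: The regioselectivity may erode, because the alkyl branch on C10 directs against the ring residue on C5. The facial selectivity may erode if the flipped half-chair takes part. The Lewis acid may oligomerise the diene before cycloaddition.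
- Fallback: a stepwise annulation with thermodynamic control of C5, which sets out from ketone 6 and returns at 14.
  - The lithium enolate of 6 is added to acetone to give the β-hydroxy ketone F1.
  - Dehydration (TsOH, benzene, removal of water) gives the isopropylidene ketone F2, a pulegone-type acceptor.
  - Copper-catalysed addition of the Grignard reagent from 2-(2-bromoethyl)-1,3-dioxolane builds the quaternary C4. Equilibration with KOH/EtOH then places the bulky C5 substituent and C17 both equatorial (1,4-trans, as in 23) and gives the keto acetal F3.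
  - Mild acid hydrolysis gives the keto aldehyde F4.
  - Intramolecular McMurry coupling (TiCl3/Zn–Cu, DME, high dilution) joins C1 to C10 and gives 14.
  - Bond connectivity and alkene position are then fixed by the tether.

**Step 3.**
- What may go wrong: The small methyl nucleophile may give insufficient enantioselectivity or competing 1,2-addition on an α-substituted enone. The crowded magnesium enolate may methylate slowly and undergo proton transfer.
- Fallback: sets out from 1 and returns at enolate 5 and ketone 6.
  - Cu/phosphoramidite-catalysed addition of Me2Zn to the unsubstituted enone 1, with TMSOTf trapping, gives the silyl enol ether F5.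
  - Dimethyl(methylidene)ammonium iodide gives the Mannich base F6.
  - Quaternisation (MeI) and elimination (NaHCO3) give the exo-methylene ketone F7.
  - Vinylmagnesium bromide with CuBr·SMe2 adds to the exocyclic carbon (C11), forming the allyl group and enolate 5 in one event. Enolate 5 is methylated as in step 3 to give 6.

**Step 9.**
- What may go wrong: Ce(IV) may oxidise the C1=C10 alkene in competition. The very lipophilic aldehyde may convert slowly. The α-branched aldehyde may partly epimerise before reduction.
- Fallback: auxiliary control, which sets out from 15 and returns at 18.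
  - Pinnick oxidation gives the acid F8.
  - The mixed pivalic anhydride and lithiated (4S)-4-benzyl-1,3-oxazolidin-2-one give the imide F9.
  - NaHMDS and allyl iodide give the (2R)-allylated imide F10, by attack on the Z-enolate anti to the benzyl group.
  - LiBH4 gives 18.

**Step 10.**
- What may go wrong: Hydroxide or the free alkoxide may open the ring of the bromobutenolide or add to it with elimination. Protodeboronation or β-hydride elimination may outrun transmetalation.
- Fallback: sets out from 18 and returns at 21.
  - The same hydroboration, then coupling with the base-stable 3-bromofuran, gives the furan alcohol F11.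
  - Photo-oxygenation (O2, rose bengal, hν, iPr2NEt, CH2Cl2, −78 °C) gives the γ-hydroxybutenolide F12 regioselectively.
  - NaBH4 reduction and lactonisation give 21.

**Step 7.**
- What may go wrong: Adventitious diimide may reduce the allyl group. The terminal alkene may migrate in hot base. The neopentyl aldehyde may form its hydrazone incompletely.
- Fallback: sets out from 12 and returns at 14.
  - NaBH4 gives the neopentyl alcohol F13.
  - NaH/CS2/MeI gives the xanthate F14.
  - Barton–McCombie deoxygenation (Bu3SnH, AIBN, toluene, reflux) gives 14.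

## Further compounds

F1 | step 6 | (2S,3S)-6-(2-hydroxypropan-2-yl)-2,3-dimethyl-2-(prop-2-en-1-yl)cyclohexan-1-one (C6 epimers) | C[C@H]1CCC(C(C)(C)O)C(=O)[C@@]1(C)CC=C
F2 | step 6 | (2S,3S)-2,3-dimethyl-6-(propan-2-ylidene)-2-(prop-2-en-1-yl)cyclohexan-1-one | C[C@H]1CCC(=C(C)C)C(=O)[C@@]1(C)CC=C
F3 | step 6 | (2S,3S,6R)-6-[4-(1,3-dioxolan-2-yl)-2-methylbutan-2-yl]-2,3-dimethyl-2-(prop-2-en-1-yl)cyclohexan-1-one | C[C@H]1CC[C@H](C(C)(C)CCC2OCCO2)C(=O)[C@@]1(C)CC=C
F4 | step 6 | 4-[(1R,3S,4S)-3,4-dimethyl-2-oxo-3-(prop-2-en-1-yl)cyclohexyl]-4-methylpentanal | C[C@H]1CC[C@H](C(C)(C)CCC=O)C(=O)[C@@]1(C)CC=C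
F5 | step 3 | trimethyl{[(3S)-3-methylcyclohex-1-en-1-yl]oxy}silane | C[C@H]1CCCC(O[Si](C)(C)C)=C1
F6 | step 3 | (3S)-2-[(dimethylamino)methyl]-3-methylcyclohexan-1-one (C2 epimers) | C[C@H]1CCCC(=O)C1CN(C)C
F7 | step 3 | (3S)-3-methyl-2-methylidenecyclohexan-1-one | C[C@H]1CCCC(=O)C1=C
F8 | step 9 | 4-[(1S,2S,4aR)-1,2,5,5-tetramethyl-1,2,3,4,4a,5,6,7-octahydronaphthalen-1-yl]butanoic acid | C[C@H]1CC[C@H]2C(=CCCC2(C)C)[C@@]1(C)CCCC(=O)O
F9 | step 9 | (4S)-4-benzyl-3-{4-[(1S,2S,4aR)-1,2,5,5-tetramethyl-1,2,3,4,4a,5,6,7-octahydronaphthalen-1-yl]butanoyl}-1,3-oxazolidin-2-one | C[C@H]1CC[C@H]2C(=CCCC2(C)C)[C@@]1(C)CCCC(=O)N1[C@@H](Cc2ccccc2)COC1=O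
F10 | step 9 | (4S)-4-benzyl-3-[(2R)-2-{2-[(1S,2S,4aR)-1,2,5,5-tetramethyl-1,2,3,4,4a,5,6,7-octahydronaphthalen-1-yl]ethyl}pent-4-enoyl]-1,3-oxazolidin-2-one | C[C@H]1CC[C@H]2C(=CCCC2(C)C)[C@@]1(C)CC[C@H](CC=C)C(=O)N1[C@@H](Cc2ccccc2)COC1=O
F11 | step 10 | (2S)-5-(furan-3-yl)-2-{2-[(1S,2S,4aR)-1,2,5,5-tetramethyl-1,2,3,4,4a,5,6,7-octahydronaphthalen-1-yl]ethyl}pentan-1-ol | C[C@H]1CC[C@H]2C(=CCCC2(C)C)[C@@]1(C)CC[C@H](CCCc1ccoc1)CO
F12 | step 10 | 5-hydroxy-4-{(4S)-4-(hydroxymethyl)-6-[(1S,2S,4aR)-1,2,5,5-tetramethyl-1,2,3,4,4a,5,6,7-octahydronaphthalen-1-yl]hexyl}furan-2(5H)-one (C5 epimers) | C[C@H]1CC[C@H]2C(=CCCC2(C)C)[C@@]1(C)CC[C@H](CCCC1=CC(=O)OC1O)CO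
F13 | step 7 | [(5S,6S,8aS)-1,5,6-trimethyl-5-(prop-2-en-1-yl)-1,2,3,5,6,7,8,8a-octahydronaphthalen-1-yl]methanol (C1 epimers) | C[C@H]1CC[C@H]2C(=CCCC2(C)CO)[C@@]1(C)CC=C
F14 | step 7 | O-{[(5S,6S,8aS)-1,5,6-trimethyl-5-(prop-2-en-1-yl)-1,2,3,5,6,7,8,8a-octahydronaphthalen-1-yl]methyl} S-methyl carbonodithioate (C1 epimers) | C[C@H]1CC[C@H]2C(=CCCC2(C)COC(=S)SC)[C@@]1(C)CC=C
A1 | alternative 1 | (+)-sclareolide | O=C1C[C@H]2[C@](C)(O1)CC[C@H]1C(C)(C)CCC[C@]21C
A2 | alternative 1 | 2-[(1R,2S,4aS)-1,2,5,5-tetramethyl-1,2,3,4,4a,5,6,7-octahydronaphthalen-1-yl]acetic acid | C[C@H]1CC[C@@H]2C(=CCCC2(C)C)[C@]1(C)CC(=O)O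
A3 | alternative 2 | (5S,6S)-5,6-dimethyl-1-(4-methylpent-3-en-1-yl)-6-(prop-2-en-1-yl)cyclohex-1-ene | C[C@H]1CCC=C(CCC=C(C)C)[C@@]1(C)CC=C
A4 | alternative 2 | (1S,2S)-1,2,5,5-tetramethyl-1-(prop-2-en-1-yl)-1,2,3,4,5,6,7,8-octahydronaphthalene | C[C@H]1CCC2=C(CCCC2(C)C)[C@@]1(C)CC=C
A5 | alternative 3 | (1R,4aR,7S)-4,4,7,8-tetramethyl-1,2,3,4,4a,5,6,7-octahydronaphthalen-1-ol | C[C@H]1CC[C@H]2C(=C1C)[C@H](O)CCC2(C)C
A6 | alternative 3 | N,N-dimethyl-2-[(1S,2S,4aR)-1,2,5,5-tetramethyl-1,2,3,4,4a,5,6,7-octahydronaphthalen-1-yl]acetamide | C[C@H]1CC[C@H]2C(=CCCC2(C)C)[C@@]1(C)CC(=O)N(C)C
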